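**Plan**
- The benzene ring of the target is hexasubstituted: OH on three alternate carbons, an isobutyryl C=O, a methyl group and the chiral side chain. Read round the ring (C1–C6, acyl carbon C7) this is a folded methyl 3,5,7-trioxononanoate with the methyl on C2 and the side chain on C4.
- Retrosynthesis: the enol O–H of the triketone ring becomes O–Me. Then the ring bond C6–C1 is cut (isobutyryl-bearing carbon to the C–OH carbon next to C–CH3; Claisen). Then C6–C7 and C4–C5 (acylations of chain polyanions), then C2–C3 (opening of an enol lactone by a propanoate enolate). The lactone goes back to syncarpic acid and (E)-4-methylpent-2-enal.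
- Forward: the tetramethylcyclohexanetrione ring is made first (steps 1–2), then the dihydropyranone ring (step 3), which is opened again (step 4). The chain grows C1–C4, C1–C6, C1–C9 (steps 4–7); the benzene ring closes last (step 8); O-demethylation ends the route (step 9).
- Stereochemistry: the single stereocentre is set in step 3 by a chiral N-heterocyclic carbene. It carries no acidic hydrogen, and the O-methyl ether blocks retro-Michael loss of the triketone ring, so it is carried unchanged to the end.

Key step: step 8

Assumption: the antipode of the triazolium precatalyst that gives the (4R)-lactone is fixed by a test run (both are commercial); chain intermediates are drawn as keto forms and are mixtures of epimers at their enolisable carbons.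

**Step 1**
Reactants: 1 2,4,6-trihydroxyacetophenone
Product: 2 2-acetyl-3-hydroxy-4,4,6,6-tetramethylcyclohex-2-ene-1,5-dione
Conditions: MeI (6 equiv), NaOMe (5 equiv), MeOH, reflux
Reagents that add atoms: iodomethane, CI
Why: Exhaustive C-methylation of the phloroglucinol enolate (dearomatising enolate alkylation) places two methyl groups on each free ring carbon, while the acetyl group blocks the third position and the product is held as a stable enol.

**Step 2**
Reactants: 2 2-acetyl-3-hydroxy-4,4,6,6-tetramethylcyclohex-2-ene-1,5-dione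
Product: 3 syncarpic acid (2,2,4,4-tetramethylcyclohexane-1,3,5-trione)
Conditions: 6 M aq. HCl, reflux
Reagents that add atoms: none
Why: Acid-mediated retro-Claisen deacylation of the β-triketone removes the acetyl group as acetic acid and leaves the ring, which has no other cleavable enolisable position.

**Step 3**
Reactants: 3 syncarpic acid; 4 (E)-4-methylpent-2-enal
Product: 5 (4R)-4-isopropyl-6,6,8,8-tetramethyl-3,4-dihydro-2H-chromene-2,5,7(6H,8H)-trione
Conditions: 4 (1.5 equiv), aminoindanol-derived N-mesityl triazolium tetrafluoroborate precatalyst (10 mol%), DBU (20 mol%), 3,3',5,5'-tetra-tert-butyldiphenoquinone (1.2 equiv), 4 Å MS, toluene, rt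
Reagents that add atoms: none
Why: Oxidative N-heterocyclic carbene catalysis (formal [3+3] annulation of a cyclic 1,3-dione with an enal): the quinone oxidises the carbene–enal adduct to the α,β-unsaturated acyl azolium, the enolate of 3 adds to its β-carbon on the face left open by the aminoindanol backbone, which sets the stereocentre, and O-acylation closes the enol lactone and frees the carbene.

**Step 4**
Reactants: 5 (4R)-4-isopropyl-6,6,8,8-tetramethyl-3,4-dihydro-2H-chromene-2,5,7(6H,8H)-trione; 6 methyl propanoate
Product: 7 methyl (5R)-5-(2-hydroxy-3,3,5,5-tetramethyl-4,6-dioxocyclohex-1-en-1-yl)-2,6-dimethyl-3-oxoheptanoate (C2 epimers)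
Conditions: 6 (2.5 equiv), LiN(iPr)2 (2.5 equiv), THF, −78 °C; then 5, −78 to −40 °C; cold 1 M HCl
Reagents that add atoms: none
Why: Crossed Claisen condensation in which the enol lactone serves as an activated ester (the carbon-nucleophile opening of enol lactones known from the Fujimoto–Belleau reaction): the ester enolate adds to the lactone C=O, the stabilised triketone enolate is expelled, the β-keto ester is shielded from a second addition as its enolate, and the stereocentre, not α to any carbonyl, is untouched.

**Step 5**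
Reactants: 7 methyl (5R)-5-(2-hydroxy-3,3,5,5-tetramethyl-4,6-dioxocyclohex-1-en-1-yl)-2,6-dimethyl-3-oxoheptanoate
Product: 8 methyl (5R)-5-(2-methoxy-3,3,5,5-tetramethyl-4,6-dioxocyclohex-1-en-1-yl)-2,6-dimethyl-3-oxoheptanoate (C2 epimers)
Conditions: Me3SiCHN2 (1.2 equiv), MeOH/toluene 1:4, 0 °C
Reagents that add atoms: (trimethylsilyl)diazomethane, C[Si](C)(C)C=[N+]=[N-]
Why: O-Methylation of a vinylogous carboxylic acid with a diazoalkane: only the cyclic β-triketone enol is acidic enough to protonate the reagent, the α-methyl β-keto ester is not, and both enol oxygens of the symmetric ring lead to the same ether.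

**Step 6**
Reactants: 8 methyl (5R)-5-(2-methoxy-3,3,5,5-tetramethyl-4,6-dioxocyclohex-1-en-1-yl)-2,6-dimethyl-3-oxoheptanoate; 9 N-methoxy-N-methylacetamide
Product: 10 methyl 4-[(1S)-1-(2-methoxy-3,3,5,5-tetramethyl-4,6-dioxocyclohex-1-en-1-yl)-2-methylpropyl]-2-methyl-3,5-dioxohexanoate (C2/C4 epimers)
Conditions: LiN(iPr)2 (2.3 equiv), THF, −78 to 0 °C; 9 (1.5 equiv), −78 to −20 °C; AcOH quench
Reagents that add atoms: none
Why: γ-Acylation of a β-keto ester dianion: the first equivalent of base removes the C2 hydrogen, the second the only other enolisable position C4, and this terminal carbanion adds to the N-methoxy-N-methyl amide to give a chelated adduct that releases the ketone only on quench (Weinreb ketone synthesis), while the tetramethylated ring offers no enolisable hydrogen.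

**Step 7**
Reactants: 10 methyl 4-[(1S)-1-(2-methoxy-3,3,5,5-tetramethyl-4,6-dioxocyclohex-1-en-1-yl)-2-methylpropyl]-2-methyl-3,5-dioxohexanoate; 11 N-methoxy-N,2-dimethylpropanamide
Product: 12 methyl 4-[(1S)-1-(2-methoxy-3,3,5,5-tetramethyl-4,6-dioxocyclohex-1-en-1-yl)-2-methylpropyl]-2,8-dimethyl-3,5,7-trioxononanoate (C2/C4 epimers)
Conditions: LiN(iPr)2 (3.4 equiv), THF, −78 to 0 °C; 11 (1.5 equiv), −78 to −20 °C; AcOH quench; used without long storage
Reagents that add atoms: none
Why: Terminal acylation of a 3,5-diketo ester trianion (Claisen-type acylation of a polyketide polyanion): once C2 and C4 are deprotonated the third equivalent removes a hydrogen of the C6 methyl group, the only acidic site left, and this primary carbanion adds to the amide, whose chelated adduct gives the isopropyl ketone on quench.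

**Step 8**
Reactants: 12 methyl 4-[(1S)-1-(2-methoxy-3,3,5,5-tetramethyl-4,6-dioxocyclohex-1-en-1-yl)-2-methylpropyl]-2,8-dimethyl-3,5,7-trioxononanoate
Product: 14 2-[(1S)-1-[2,4,6-trihydroxy-3-methyl-5-(2-methylpropanoyl)phenyl]-2-methylpropyl]-3-methoxy-4,4,6,6-tetramethylcyclohex-2-ene-1,5-dione, via 2-acylcyclohexane-1,3,5-trione 13 (not isolated)
Conditions: Mg(OMe)2 (4 equiv), MeOH, rt to 50 °C; cold 1 M HCl
Reagents that add atoms: none
Why: Mg(OMe)2 turns 12 into a chelated polyenolate whose most acidic and least hindered carbon, the C6 methylene between the 5- and 7-ketones, adds to the ester carbonyl C1; methoxide leaves and the 2-acylcyclohexane-1,3,5-trione 13 enolises at once to the benzene ring, which makes the step irreversible. The closest known reaction type is the magnesium methoxide-templated intramolecular Claisen (Dieckmann-type) cyclisation of 3,5,7-trioxo esters to acylphloroglucinols, the laboratory counterpart of polyketide folding. The six-membered carbocycle closes in a 6-exo-trig mode, the enolate carbon attacking an ester C=O whose oxygen stays outside the new ring. No stereocentre is formed; the side-chain centre has no acidic hydrogen, and the O-methyl ether, which is unchanged by methoxide exchange in methanol, keeps the triketone ring from acting as an enolate donor in a retro-Michael cleavage. The selectivity needed is C6-to-C1 acylation over aldol closure (C2 onto C7, C8 onto C3) and over lactonisation of the C5 enolate oxygen onto C1: both aldol modes would create a quaternary carbon that cannot aromatise and so revert, the methyl-bearing C2 is the least acidic position so the ester stays electrophilic, and any 2-pyrone is reopened by methoxide.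

**Step 9**
Reactants: 14 2-[(1S)-1-[2,4,6-trihydroxy-3-methyl-5-(2-methylpropanoyl)phenyl]-2-methylpropyl]-3-methoxy-4,4,6,6-tetramethylcyclohex-2-ene-1,5-dione
Product: 15 2-[(1S)-1-[2,4,6-trihydroxy-3-methyl-5-(2-methylpropanoyl)phenyl]-2-methylpropyl]-3-hydroxy-4,4,6,6-tetramethylcyclohex-2-ene-1,5-dione (CNP0210316.1)
Conditions: LiCl (10 equiv), DMSO, 100 °C, argon; cold 0.5 M HCl
Reagents that add atoms: none
Why: Nucleophilic O-demethylation of a vinylogous methyl ester (SN2 at the methyl group, Krapcho-type dealkylation): chloride attacks the unhindered O–CH3 carbon because the ring carbon is shielded by the adjacent quaternary centre, the product forms as its lithium enolate with the phenols still protonated, and no bond to the stereocentre is touched.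

**Compound list**
1 | 2,4,6-trihydroxyacetophenone | CC(=O)c1c(O)cc(O)cc1O | starting material
2 | 2-acetyl-3-hydroxy-4,4,6,6-tetramethylcyclohex-2-ene-1,5-dione | CC(=O)C1=C(O)C(C)(C)C(=O)C(C)(C)C1=O | intermediate
3 | syncarpic acid (2,2,4,4-tetramethylcyclohexane-1,3,5-trione) | CC1(C)C(=O)CC(=O)C(C)(C)C1=O | intermediate
4 | (E)-4-methylpent-2-enal | CC(C)/C=C/C=O | starting material
5 | (4R)-4-isopropyl-6,6,8,8-tetramethyl-3,4-dihydro-2H-chromene-2,5,7(6H,8H)-trione | O=C1C[C@@H](C2=C(O1)C(C)(C)C(=O)C(C)(C)C2=O)C(C)C | intermediate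
6 | methyl propanoate | CCC(=O)OC | starting material
7 | methyl (5R)-5-(2-hydroxy-3,3,5,5-tetramethyl-4,6-dioxocyclohex-1-en-1-yl)-2,6-dimethyl-3-oxoheptanoate | COC(=O)C(C)C(=O)C[C@@H](C1=C(O)C(C)(C)C(=O)C(C)(C)C1=O)C(C)C | intermediate
8 | methyl (5R)-5-(2-methoxy-3,3,5,5-tetramethyl-4,6-dioxocyclohex-1-en-1-yl)-2,6-dimethyl-3-oxoheptanoate | COC(=O)C(C)C(=O)C[C@@H](C1=C(OC)C(C)(C)C(=O)C(C)(C)C1=O)C(C)C | intermediate
9 | N-methoxy-N-methylacetamide | CC(=O)N(C)OC | starting material
10 | methyl 4-[(1S)-1-(2-methoxy-3,3,5,5-tetramethyl-4,6-dioxocyclohex-1-en-1-yl)-2-methylpropyl]-2-methyl-3,5-dioxohexanoate | COC(=O)C(C)C(=O)C(C(C)=O)[C@@H](C1=C(OC)C(C)(C)C(=O)C(C)(C)C1=O)C(C)C | intermediate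
11 | N-methoxy-N,2-dimethylpropanamide | CC(C)C(=O)N(C)OC | starting material
12 | methyl 4-[(1S)-1-(2-methoxy-3,3,5,5-tetramethyl-4,6-dioxocyclohex-1-en-1-yl)-2-methylpropyl]-2,8-dimethyl-3,5,7-trioxononanoate | COC(=O)C(C)C(=O)C(C(=O)CC(=O)C(C)C)[C@@H](C1=C(OC)C(C)(C)C(=O)C(C)(C)C1=O)C(C)C | intermediate
13 | 4-[(1S)-1-(2-methoxy-3,3,5,5-tetramethyl-4,6-dioxocyclohex-1-en-1-yl)-2-methylpropyl]-6-methyl-2-(2-methylpropanoyl)cyclohexane-1,3,5-trione | CC1C(=O)C(C(=O)C(C)C)C(=O)C([C@@H](C2=C(OC)C(C)(C)C(=O)C(C)(C)C2=O)C(C)C)C1=O | intermediate (not isolated)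
14 | 2-[(1S)-1-[2,4,6-trihydroxy-3-methyl-5-(2-methylpropanoyl)phenyl]-2-methylpropyl]-3-methoxy-4,4,6,6-tetramethylcyclohex-2-ene-1,5-dione | Cc1c(O)c(C(=O)C(C)C)c(O)c([C@@H](C2=C(OC)C(C)(C)C(=O)C(C)(C)C2=O)C(C)C)c1O | intermediate
15 | 2-[(1S)-1-[2,4,6-trihydroxy-3-methyl-5-(2-methylpropanoyl)phenyl]-2-methylpropyl]-3-hydroxy-4,4,6,6-tetramethylcyclohex-2-ene-1,5-dione | Cc1c(O)c(C(=O)C(C)C)c(O)c([C@@H](C2=C(O)C(C)(C)C(=O)C(C)(C)C2=O)C(C)C)c1O | target

**Totals**
Total steps: 9. Longest linear sequence: 9 steps (1 to 15).

**Steps most likely to fail**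

Step 6. Acyl transfer to the β-branched C4 carbanion may be slow, so that proton transfer from the acetyl group of 9 to the dianion returns 8. The fallback sets out from 8 and comes back at 10. The same dianion is added at −78 °C to acetaldehyde, a smaller and far more electrophilic partner, to give the aldol adduct methyl 5-hydroxy-4-[(1S)-1-(2-methoxy-3,3,5,5-tetramethyl-4,6-dioxocyclohex-1-en-1-yl)-2-methylpropyl]-2-methyl-3-oxohexanoate F1 as a diastereomer mixture. Dess–Martin oxidation of the secondary alcohol (NaHCO3, CH2Cl2, 0 °C) then gives 10.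

Step 7. Proton transfer from the α-hydrogen of the isobutyryl donor to the C6 carbanion, or attack of that carbanion on the neighbouring enol ether carbon, may outrun the intermolecular acylation. The fallback sets out from 10 and comes back at 12. The trianion is added at −78 °C to isobutyraldehyde to give methyl 7-hydroxy-4-[(1S)-1-(2-methoxy-3,3,5,5-tetramethyl-4,6-dioxocyclohex-1-en-1-yl)-2-methylpropyl]-2,8-dimethyl-3,5-dioxononanoate F2. Dess–Martin oxidation of the carbinol then gives 12.

Step 8. Methoxide may add to the crowded C3 or C5 ketone and cleave an acyl arm from C4 (retro-Claisen), or the C5 enolate oxygen may close onto the ester, faster than C6 closes onto C1. The fallback sets out from 3 and comes back at 15; it brings the benzene ring in ready-made and gives up the enantiocontrol of step 3.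
- Knoevenagel condensation of 3 with isobutyraldehyde (piperidine cat., CH2Cl2) gives 2-(2-methylpropylidene)-4,4,6,6-tetramethylcyclohexane-1,3,5-trione F3.
- Friedel–Crafts acylation of commercial 2-methylbenzene-1,3,5-triol with isobutyryl chloride (AlCl3, nitrobenzene) gives 1-(2,4,6-trihydroxy-3-methylphenyl)-2-methylpropan-1-one F4.
- F4 adds through its only free ring carbon to F3 (NaH, THF, rt; Friedel–Crafts-type Michael addition) to give racemic 2-[1-[2,4,6-trihydroxy-3-methyl-5-(2-methylpropanoyl)phenyl]-2-methylpropyl]-3-hydroxy-4,4,6,6-tetramethylcyclohex-2-ene-1,5-dione F5.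
- Preparative chromatography on a chiral stationary phase separates the S enantiomer, 15.

**Further compounds**
F1 | step 6 | methyl 5-hydroxy-4-[(1S)-1-(2-methoxy-3,3,5,5-tetramethyl-4,6-dioxocyclohex-1-en-1-yl)-2-methylpropyl]-2-methyl-3-oxohexanoate | COC(=O)C(C)C(=O)C(C(C)O)[C@@H](C1=C(OC)C(C)(C)C(=O)C(C)(C)C1=O)C(C)C
F2 | step 7 | methyl 7-hydroxy-4-[(1S)-1-(2-methoxy-3,3,5,5-tetramethyl-4,6-dioxocyclohex-1-en-1-yl)-2-methylpropyl]-2,8-dimethyl-3,5-dioxononanoate | COC(=O)C(C)C(=O)C(C(=O)CC(O)C(C)C)[C@@H](C1=C(OC)C(C)(C)C(=O)C(C)(C)C1=O)C(C)C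
F3 | step 8 | 2-(2-methylpropylidene)-4,4,6,6-tetramethylcyclohexane-1,3,5-trione | CC(C)C=C1C(=O)C(C)(C)C(=O)C(C)(C)C1=O
F4 | step 8 | 1-(2,4,6-trihydroxy-3-methylphenyl)-2-methylpropan-1-one | Cc1c(O)cc(O)c(C(=O)C(C)C)c1O
F5 | step 8 | racemic 2-[1-[2,4,6-trihydroxy-3-methyl-5-(2-methylpropanoyl)phenyl]-2-methylpropyl]-3-hydroxy-4,4,6,6-tetramethylcyclohex-2-ene-1,5-dione | Cc1c(O)c(C(=O)C(C)C)c(O)c(C(C2=C(O)C(C)(C)C(=O)C(C)(C)C2=O)C(C)C)c1O
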